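in all of them: catalyst 1.5 mol%
- winter: substrate 0.54 M; run made earlier
- dusk: substrate 1.2 M; run made earlier
- flask: substrate 0.80 M; time 5.0 h

- winter (time / h: isomer of the product / %, target / %): 0.250: 23.4, 56.7; 0.833: 23.4, 57.0; 1.33: 23.6, 57.3; 2.00: 23.5, 57.2; 3.00: 23.7, 57.0; 4.00: 23.8, 56.5
- dusk (time / h: isomer of the product / %, target / %): 0.333: 17.2, 68.6; 0.500: 17.6, 68.0; 0.833: 17.7, 68.6; 1.33: 17.3, 68.4; 2.50: 17.1, 68.4; 4.00: 17.5, 68.0

(each reading ± 0.3 percentage points)

1. share of isomer of the product in isomer of the product plus target at 2.0 s
2. share of isomer of the product in isomer of the product plus target at 5.0 h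

- a reading or a percentage of target counts all its forms, free or not

**The trap.** A plateau share that shifts with the charge invites a reaction order, but a ceiling on one species can shift it too. Winter averages 23.6% isomer and 57.0% target, so its share is 29.3% and the remainder, substrate, is 19.5%. Dusk averages 68.3% target and leaves 14.3% substrate.

**Turned round.** What must be true for this flask to leave the winter share? Its target must pass a ceiling. Winter substrate, 0.105 M, is lower than dusk's 0.171 M, so we place winter under the ceiling. Target per substrate reads 2.92 in winter but 4.78 in dusk, and we take that excess as crystals. Winter's ratio times dusk substrate gives the solubility limit S, 0.500 M. We call 0.879 M the critical charge c*, the charge whose plateau target just reaches S. This flask, at 0.80 M, stands 0.0409 of a decade below c*, so we expect no crystals and the winter share at 5.0 h. No reading bears on 2.0 s, which precedes the earliest.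

**The forecast.** Holding that “this is not a simple isomer equilibrium”, it gives 24.4% (23.7% to 25.1%), below our 29.3%, and 45% (8% to 100%) at the early time.

**The result.** This flask gives 28.2% at 2.0 s and 29.3% at 5.0 h, with crystals at 0%; the falling out of target changes nothing in its share.

    substrate + catalyst ⇌ target + catalyst, rate k1*[substrate]*[catalyst] forward; the back reaction follows from the equilibrium constant (K = 2.90, k = 13.0 M⁻¹ s⁻¹)
    substrate + catalyst ⇌ isomer of the product + catalyst, rate k2*[substrate]*[catalyst] forward; the back reaction follows from the equilibrium constant (K = 1.20, k = 5.10 M⁻¹ s⁻¹)
    crystals ⇌ target, rate k3*(cs3 - [target]) while solid is left; crystals form when [target] > cs3 (solubility = 0.500 M, k = 0.710 s⁻¹)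

**The neighbour.** A neighbouring flask, the same recipe charged at 1.4 M, stands 0.202 of a decade above c*. Holding its dissolved target at S with winter's ratios, we reckon isomer at 14.8% of the charge and a share of 16.9%. At 5.0 h the neighbouring flask shows isomer 14.8%, target 72.9% with crystals 37.2% counted in, and a share of 16.9%.

(The earlier runs and the new flask were generated by integration for substances that don't exist.)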